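**Plan**

1. Numbering (biogenetic): N1/C2/C7 are the indoline N, C-2 and C-3. C16(H)(CO2Me)–C17 and C18–C19 are the two two-carbon bridges from C2 to the spiro carbon C20. C6–C5 join C7 to N4, C3–C14–C15(OH) close the pyrrolidine, and C21 is the ester carbon on C7.
2. Cuts, in retrosynthetic order: C15–OH back to the ketone; C17–C20 (transannular Michael addition to a C16 acrylate, C17 from formaldehyde); N4–C5 (reductive amination); then C19–C20 and C2–C7 together, which splits the molecule into dienoate 7 and β-keto ester 8; 7 comes from carbamate 4 and enynoate 6 (N1–C2).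
3. Forward: the pyrrolidine comes ready-made in 8. The key step joins the halves (C19–C20) and closes the indoline (C2–C7). Then the azocine (N4–C5), then the cyclohexane (C17–C20), which completes the bicyclo[4.2.2] core, then ketone reduction.
4. Enabling feature: in 7 the C16 ester is conjugated through C2, which carries N1, to the C18=C19 vinyl group (a 3-amido-2,4-dienoate). C19 (δ) and, after one proton shift, C2 (β) are therefore electrophilic in turn, and their partners C20 and C7 are both enolizable carbons, C20 made the more acidic by a removable ester.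
5. Stereochemistry: C2 and C7 arise together in the key step (absolute sense from a chiral crown ether on K+, relative sense from the ring-closing transition state). C20 stays epimerizable and is fixed by the transannular closure, because N4 is already tied to C7. C16 is set by kinetic protonation in that step and C15 by (R)-CBS reduction.

Key step: step 5

Assumption: the (S,S)-host is taken to induce the 2R,7S series; should the sense be the reverse, the (R,R)-host is used with no other change.

**Route**

Step 1
Reactants: 1 methyl 2-(2-nitrophenyl)acetate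
Product: 3 methyl 2-[2-(methoxycarbonylamino)phenyl]acetate, via aniline ester 2 (not isolated)
Conditions: H2 (1 atm), Pd/C, MeOH, rt; filter, evaporate; ClCO2Me, pyridine, CH2Cl2, 0 °C
Reagents that add atoms: methyl chloroformate, COC(=O)Cl
Why: Catalytic hydrogenation of the nitroarene gives the aniline, which is acylated at once (carbamate formation) before it can lactamize to oxindole; no stereocentre.

Step 2
Reactants: 3 methyl 2-[2-(methoxycarbonylamino)phenyl]acetate
Product: 4 methyl 2-[2-(methoxycarbonylamino)phenyl]pent-4-enoate (racemic)
Conditions: LiN(SiMe3)2 (2.1 equiv), THF, −78 °C; allyl bromide (1.05 equiv), −78 → −30 °C; aq. NH4Cl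
Reagents that add atoms: allyl bromide, C=CCBr
Why: N,C-dianion alkylation: the ester enolate is the more nucleophilic site and should be allylated once (enolate alkylation); the new centre is racemic and is planarized again in step 5.

Step 3
Reactants: 5 but-1-en-3-yne
Product: 6 methyl pent-4-en-2-ynoate
Conditions: n-BuLi, THF, −78 °C; ClCO2Me, −78 → 0 °C
Reagents that add atoms: methyl chloroformate, COC(=O)Cl
Why: Deprotonation of the terminal alkyne and C-acylation of the acetylide with a chloroformate, the standard ynoate synthesis.

Step 4
Reactants: 4 methyl 2-[2-(methoxycarbonylamino)phenyl]pent-4-enoate; 6 methyl pent-4-en-2-ynoate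
Product: 7 3-amido-2,4-dienoate (E/Z mixture, racemic)
Conditions: Cs2CO3 (0.2 equiv), MeCN, 0 °C → rt
Reagents that add atoms: none
Why: Base-catalysed conjugate addition (hydroamidation) of the carbamate N–H, the most acidic site of 4, to the alkyne β-carbon of the ynoate should give the β-amido dienoate; the alkene geometry is lost again in step 5.

Step 5
Reactants: 7 3-amido-2,4-dienoate; 8 1-tert-butyl 2-ethyl 3-oxopyrrolidine-1,2-dicarboxylate (0.98 equiv)
Product: 10 (2R,7S)-indoline keto diester (both C20 epimers), via conjugated 1,6-adduct 9 (not isolated)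
Conditions: KOt-Bu (0.3 equiv), (S,S)-bis(1,1′-binaphthyl-2,2′-diyl)-22-crown-6 (0.3 equiv), t-BuOH (2 equiv), toluene, −40 → 0 °C; AcOH quench
Reagents that add atoms: none
Why: Proposed new method: the potassium enolate of 8 adds to C19, the open δ-terminus of the 3-amido-2,4-dienoate 7 (vinylogous 1,6-Michael addition, C19–C20), the dienolate is reprotonated to the conjugated β-amido acrylate 9, and once 8 (pKa about 12) is consumed the base reaches the arylacetate C7–H (pKa about 24), whose enolate closes the indoline by 5-exo-trig Michael addition to C2 (C2–C7). Closest known reaction types: 1,6-addition of β-keto esters to δ-unsubstituted dienoates, base-mediated 5-exo Michael cyclization onto β-amido acrylates, and chiral crown ether/KOt-Bu-catalysed Michael additions of phenylacetate esters. C2 and C7 are created together in the ring closure: the chiral host on K+ selects the enolate face (absolute sense), and an open transition state that keeps the planar enolate carbon C21 over the C18 methylene and away from the developing C16 enolate should put the allyl group (C6) cis to the C16 arm (relative sense); C20 forms as a mixture and is erased in step 6. The selectivities needed are 1,6- over 1,4-attack in the first addition, secured by the fully substituted, nitrogen-bearing C2 against the unhindered CH2 terminus, and the order of the two additions, secured by the pKa gap that keeps all base on 8 until the vinyl group is gone. t-BuOH is there to protonate the C16 ester enolate before it can expel N1 or revert.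

Step 6
Reactants: 10 (2R,7S)-indoline keto diester
Product: 11 N-Boc amino ketone (both C20 epimers)
Conditions: LiCl, H2O (2 equiv), DMSO, 130 °C
Reagents that add atoms: none
Why: Krapcho dealkoxycarbonylation is specific for the β-keto ester and leaves C20 as an epimerizable CH next to the ketone, which is what step 10 needs.

Step 7
Reactants: 11 N-Boc amino ketone
Product: 13 C16-hydroxymethyl ester (epimers at C16/C20), via bis-silyl derivative 12 (not isolated)
Conditions: LiN(iPr)2/Me3SiCl (premixed, 2.5/3 equiv), THF, −78 °C; pentane, filter; CH2O (monomeric, 1.2 equiv), Me3SiOTf (10 mol %), CH2Cl2, −78 °C; aq. citric acid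
Reagents that add atoms: formaldehyde, C=O
Why: In situ silylation turns the C16 ester into its silyl ketene acetal before the enolate can expel N1 and masks the ketone as its enol ether, and the Mukaiyama aldol addition to formaldehyde should then occur at the far more nucleophilic ketene acetal; the C16 centre is a mixture and becomes sp2 in step 10.

Step 8
Reactants: 13 C16-hydroxymethyl ester
Product: 14 aldehyde (C5)
Conditions: O3, CH2Cl2/MeOH, −78 °C; Me2S, −78 °C → rt
Reagents that add atoms: ozone, [O-][O+]=O
Why: Ozonolysis of the only C=C bond (the terminal allyl group) with reductive work-up should give the aldehyde one carbon shorter.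

Step 9
Reactants: 14 aldehyde (C5)
Product: 16 azocine amino ketone, via amino aldehyde 15 (not isolated)
Conditions: CF3CO2H/CH2Cl2 (1:4), 0 °C; evaporate; NaBH(OAc)3, AcOH, ClCH2CH2Cl (0.005 M), 0 °C → rt; aq. NaHCO3
Reagents that add atoms: none
Why: Acidolysis of the Boc group frees N4, and intramolecular reductive amination with the C5 aldehyde (eight-membered ring closed by N4–C5 bond formation at high dilution) should give the azocine, NaBH(OAc)3 leaving the ketone untouched.

Step 10
Reactants: 16 azocine amino ketone
Product: 19 pentacyclic ketone, via mesylate 17 (not isolated), via acrylate 18 (not isolated)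
Conditions: MsCl, Et3N, CH2Cl2, −20 °C; solvent switch; Cs2CO3, MeCN, rt → 40 °C; aq. NH4Cl
Reagents that add atoms: none
Why: Mesylation and E1cB elimination give the C16 acrylate, and the C20 enolate of the amino ketone adds to C17 across the eight-membered ring (transannular 6-endo-trig Michael addition); because N4 is already tied to C7 by the C5–C6 bridge, C20 can only form with N4 cis to C7, and C16 is set by kinetic protonation of the ester enolate from the face turned to the C18–C19 bridge, away from C6.

Step 11
Reactants: 19 pentacyclic ketone
Product: 20 target compound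
Conditions: (R)-2-methyl-CBS-oxazaborolidine (0.5 equiv), catecholborane (2.5 equiv), CH2Cl2/toluene, −78 → −40 °C; MeOH; aq. NaHCO3
Reagents that add atoms: none
Why: Corey–Bakshi–Shibata reduction under reagent control: the (R)-catalyst distinguishes the quaternary C20 side from the C14 methylene side of the ketone and should deliver hydride to give the 15S alcohol, OH cis to C19.

**Compound list**

1 | methyl 2-(2-nitrophenyl)acetate | COC(=O)Cc1ccccc1[N+](=O)[O-] | starting material
2 | methyl 2-(2-aminophenyl)acetate | COC(=O)Cc1ccccc1N | intermediate
3 | methyl 2-[2-(methoxycarbonylamino)phenyl]acetate | COC(=O)Cc1ccccc1NC(=O)OC | intermediate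
4 | methyl 2-[2-(methoxycarbonylamino)phenyl]pent-4-enoate (racemic) | COC(=O)C(CC=C)c1ccccc1NC(=O)OC | intermediate
5 | but-1-en-3-yne (vinylacetylene) | C=CC#C | starting material
6 | methyl pent-4-en-2-ynoate | COC(=O)C#CC=C | intermediate
7 | methyl 3-[N-(methoxycarbonyl)-2-(1-methoxy-1-oxopent-4-en-2-yl)anilino]penta-2,4-dienoate (2E/2Z mixture, racemic) | COC(=O)C=C(C=C)N(C(=O)OC)c1ccccc1C(CC=C)C(=O)OC | intermediate
8 | 1-tert-butyl 2-ethyl 3-oxopyrrolidine-1,2-dicarboxylate (racemic) | CCOC(=O)C1N(C(=O)OC(C)(C)C)CCC1=O | starting material
9 | 1-tert-butyl 2-ethyl 2-{5-methoxy-3-[N-(methoxycarbonyl)-2-(1-methoxy-1-oxopent-4-en-2-yl)anilino]-5-oxopent-3-enyl}-3-oxopyrrolidine-1,2-dicarboxylate (conjugated 1,6-adduct, stereoisomer mixture) | CCOC(=O)C1(CCC(=CC(=O)OC)N(C(=O)OC)c2ccccc2C(CC=C)C(=O)OC)N(C(=O)OC(C)(C)C)CCC1=O | intermediate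
10 | 1-tert-butyl 2-ethyl 2-{2-[(2R,3S)-3-allyl-1,3-bis(methoxycarbonyl)-2-(2-methoxy-2-oxoethyl)indolin-2-yl]ethyl}-3-oxopyrrolidine-1,2-dicarboxylate (2R,7S in biogenetic numbering; both C20 epimers) | COC(=O)C[C@@]1(CCC2(C(=O)OCC)N(C(=O)OC(C)(C)C)CCC2=O)N(C(=O)OC)c2ccccc2[C@@]1(C(=O)OC)CC=C | intermediate
11 | tert-butyl 2-{2-[(2R,3S)-3-allyl-1,3-bis(methoxycarbonyl)-2-(2-methoxy-2-oxoethyl)indolin-2-yl]ethyl}-3-oxopyrrolidine-1-carboxylate (both C20 epimers) | COC(=O)C[C@@]1(CCC2N(C(=O)OC(C)(C)C)CCC2=O)N(C(=O)OC)c2ccccc2[C@@]1(C(=O)OC)CC=C | intermediate
12 | bis(trimethylsilyl) derivative of 11: trimethylsilyl ketene acetal of the CH2CO2Me ester and trimethylsilyl enol ether of the ketone (drawn as the C14=C15 isomer) | COC(O[Si](C)(C)C)=C[C@@]1(CCC2N(C(=O)OC(C)(C)C)CC=C2O[Si](C)(C)C)N(C(=O)OC)c2ccccc2[C@@]1(C(=O)OC)CC=C | intermediate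
13 | hydroxymethyl derivative of 11: the CH2CO2Me group has become CH(CH2OH)CO2Me (epimers at C16 and C20) | COC(=O)C(CO)[C@@]1(CCC2N(C(=O)OC(C)(C)C)CCC2=O)N(C(=O)OC)c2ccccc2[C@@]1(C(=O)OC)CC=C | intermediate
14 | aldehyde from 13: the allyl group on C7 has become CH2CHO | COC(=O)C(CO)[C@@]1(CCC2N(C(=O)OC(C)(C)C)CCC2=O)N(C(=O)OC)c2ccccc2[C@@]1(C(=O)OC)CC=O | intermediate
15 | amino aldehyde from 14, Boc removed (handled as its trifluoroacetate salt) | COC(=O)C(CO)[C@@]1(CCC2NCCC2=O)N(C(=O)OC)c2ccccc2[C@@]1(C(=O)OC)CC=O | intermediate
16 | azocine amino ketone: N4 bonded to C5, eight-membered ring N4–C5–C6–C7–C2–C18–C19–C20 fused to the indoline and to the pyrrolidin-3-one; (2R,7S), epimers at C16 and C20 | COC(=O)C(CO)[C@]12CCC3N(CC[C@]1(C(=O)OC)c1ccccc1N2C(=O)OC)CCC3=O | intermediate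
17 | methanesulfonate of the primary alcohol of 16 | COC(=O)C(COS(C)(=O)=O)[C@]12CCC3N(CC[C@]1(C(=O)OC)c1ccccc1N2C(=O)OC)CCC3=O | intermediate
18 | acrylate: C2 of the azocine amino ketone carries C(=CH2)CO2Me | COC(=O)C(=C)[C@]12CCC3N(CC[C@]1(C(=O)OC)c1ccccc1N2C(=O)OC)CCC3=O | intermediate
19 | pentacyclic 15-ketone, (2R,7S,16R,20R) | COC(=O)[C@@H]1C[C@@]23CC[C@@]14N(C(=O)OC)c1ccccc1[C@@]4(C(=O)OC)CCN2CCC3=O | intermediate
20 | target compound CNP0144467.1, (2R,7S,15S,16R,20R) | COC(=O)[C@@H]1C[C@@]23CC[C@@]14N(C(=O)OC)c1ccccc1[C@@]4(C(=O)OC)CCN2CC[C@@H]3O | target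

**Step count**

Total steps: 11. Longest linear sequence: 10 steps (steps 1, 2, 4, 5, 6, 7, 8, 9, 10, 11); step 3 is a one-step side branch.

**Steps most likely to fail**

Step 5 (Proposed new method). Several processes could defeat it:
- ring closure of the arylacetate enolate onto C2 before C19 has reacted, which strands an unreactive vinyl group;
- transfer of the methoxycarbonyl group from N1 to the C7 enolate;
- ring-opening of the adduct by loss of N1 from the C16 enolate, with scrambling at C2;
- weak enantiofacial discrimination by the crown.

The fallback sets out from 7 and 8 and comes back to the route at 10. The conjugate addition is run by itself with DBU (10 mol %) in toluene at room temperature, a standard vinylogous Michael addition of a β-keto ester, and 9 is isolated. 9 is then closed with KOt-Bu/18-crown-6 and t-BuOH in THF at −40 °C (base-mediated 5-exo Michael cyclization), which should give 10 together with the mirror image of 10 F1. 10 is separated from F1 by preparative chromatography on a chiral stationary phase and enters step 6.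

Step 9. The medium-ring closure may lose to intermolecular condensation, to aldol condensation between the aldehyde and the ketone, or to reduction of the aldehyde before the cyclic iminium ion has formed.

The fallback sets out from 14 and comes back at 16, closing the ring by N-alkylation instead. The aldehyde of 14 is reduced selectively with NaBH4 in MeOH/CH2Cl2 at −78 °C, and on acidic work-up the γ-hydroxy ester should close to the spiro-γ-lactone F2. HBr in MeOH opens the lactone to the γ-bromo methyl ester and removes the Boc group, giving the bromo amine F3 as its hydrobromide. K2CO3 with NaI (cat.) in MeCN at high dilution then closes the azocine by intramolecular N-alkylation to give 16.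

Step 10. The C16 ester enolate may be protonated from the wrong face, C16 may epimerize afterwards, or enolization towards C20 may be too slow for the transannular addition.

The fallback sets out from 16 and comes back at 19, and sets C16 by hydrogenation instead. Dess–Martin periodinane oxidizes the primary alcohol of 16 to the formyl ester F4. Piperidinium acetate in toluene at 60 °C should close the six-membered ring by transannular aldol condensation of the C20 ketone enol onto the formyl group with loss of water, giving the C16=C17 unsaturated keto ester F5. Hydrogenation (H2, Pd/C, EtOAc) from the face turned to the C18–C19 bridge should give 19.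

Further compounds
F1 | step 5 | mirror image of 10 (2S,7R; both C20 epimers) | COC(=O)C[C@]1(CCC2(C(=O)OCC)N(C(=O)OC(C)(C)C)CCC2=O)N(C(=O)OC)c2ccccc2[C@]1(C(=O)OC)CC=C
F2 | step 9 | spiro-γ-lactone from 14 (C21 carbonyl joined through O to C5; Boc, ketone and CH(CH2OH)CO2Me unchanged) | COC(=O)C(CO)[C@@]1(CCC2N(C(=O)OC(C)(C)C)CCC2=O)N(C(=O)OC)c2ccccc2[C@@]13CCOC3=O
F3 | step 9 | bromo amine (free base shown, handled as hydrobromide): C7 carries CO2Me and CH2CH2Br, N4 is NH | COC(=O)C(CO)[C@@]1(CCC2NCCC2=O)N(C(=O)OC)c2ccccc2[C@@]1(C(=O)OC)CCBr
F4 | step 10 | formyl ester from 16: C2 carries CH(CHO)CO2Me | COC(=O)C(C=O)[C@]12CCC3N(CC[C@]1(C(=O)OC)c1ccccc1N2C(=O)OC)CCC3=O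
F5 | step 10 | C16=C17 unsaturated pentacyclic keto ester | COC(=O)C1=C[C@@]23CC[C@@]14N(C(=O)OC)c1ccccc1[C@@]4(C(=O)OC)CCN2CCC3=O
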